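**Retrosynthetic overview**
1. Target 6 ⇒ 1-heptadecyl-3,5-dimethoxybenzene 4. Both quinone C=O groups are made last: C–H → C–O at the ring carbon between the chain and one OMe, and oxidative demethylation of the OMe para to it. The two ortho/para sites C2 and C6 of 4 are equivalent by symmetry.
2. 4 ⇒ hexadecylmagnesium bromide 2 + 3,5-dimethoxybenzyl bromide 3, by benzylic Csp3–Csp3 coupling (C16 + ArCH2 gives the C17 chain).
3. 2 ⇒ 1-bromohexadecane 1 + Mg.
4. Rings: no ring is built. The benzene ring bought in 3 becomes the quinone ring in the last step.

Assumption: the target has no stereocentre and no stereogenic double bond, so it is made as the single achiral compound drawn.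

**Step 1**
Reactants: 1 1-bromohexadecane
Product: 2 hexadecylmagnesium bromide (about 0.5 M stock solution in THF, titrated, used without purification)
Conditions: Mg turnings (1.3 equiv), I2 (cat.), THF, 45 °C, slow addition of 1, 2 h
Reagents that add atoms: magnesium, [Mg]
Why: Grignard formation by insertion of Mg into a primary C–Br bond; slow addition of the bromide to excess Mg keeps Wurtz coupling low.

**Step 2**
Reactants: 2 hexadecylmagnesium bromide; 3 3,5-dimethoxybenzyl bromide
Product: 4 1-heptadecyl-3,5-dimethoxybenzene
Conditions: Li2CuCl4 (3 mol%), THF, −10 °C → rt, 2 (1.2 equiv) added dropwise to 3; aq. NH4Cl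
Reagents that add atoms: none
Why: Copper-catalysed Kumada-type Csp3–Csp3 coupling of a primary alkyl Grignard with a reactive benzylic bromide; the aryl methyl ethers are inert, and inverse addition at low temperature suppresses halogen–metal exchange and bibenzyl formation.

**Step 3**
Reactants: 4 1-heptadecyl-3,5-dimethoxybenzene
Product: 6 2-heptadecyl-6-methoxy-1,4-benzoquinone (target), via 2-heptadecyl-4,6-dimethoxyphenol 5 (not isolated)
Conditions: 3,6-di-tert-butyl-9-mesityl-10-phenylacridinium BF4 (5 mol%), TEMPO (10 mol%), O2 (1 atm), H2O (20 equiv), DCE/MeCN 1:1 (0.05 M), 450 nm LEDs, 25 °C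
Reagents that add atoms: water, O
Why: Proposed new method: a four-electron photoredox arene-to-quinone cascade (4 + 2 H2O + 2 O2 → 6 + MeOH + 2 H2O2) in which the excited acridinium (about +2.1 V vs SCE) oxidises 4 (about +1.5 V) to its cation radical, water adds at C2/C6 (para to one OMe and ortho to the other, the usual site of attack on 1,3-dimethoxyarenes; the carbon between the two OMe groups is less reactive and cannot lead to a p-quinone), and TEMPO/O2 aromatise the adduct to phenol 5; 5 (about +1.0 V) is then oxidised in preference to 4, water adds ipso at the para OMe carbon and the hemiketal loses methanol to give the quinone, which is too electron-poor to be oxidised further, while the benzylic C–H sits on a carbon meta to both OMe groups where the cation radical carries little spin, so side-chain oxidation should be slow; the closest known reaction types are acridinium-photoredox site-selective arene C–H amination and hydroxylation through arene cation radicals, and the oxidative demethylation of p-methoxyphenols to p-quinones.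

**Compound list**
1 | 1-bromohexadecane | CCCCCCCCCCCCCCCCBr | starting material
2 | hexadecylmagnesium bromide | CCCCCCCCCCCCCCCC[Mg]Br | intermediate
3 | 3,5-dimethoxybenzyl bromide (1-(bromomethyl)-3,5-dimethoxybenzene) | COc1cc(CBr)cc(OC)c1 | starting material
4 | 1-heptadecyl-3,5-dimethoxybenzene | CCCCCCCCCCCCCCCCCc1cc(OC)cc(OC)c1 | intermediate
5 | 2-heptadecyl-4,6-dimethoxyphenol | CCCCCCCCCCCCCCCCCc1cc(OC)cc(OC)c1O | intermediate
6 | 2-heptadecyl-6-methoxy-1,4-benzoquinone | CCCCCCCCCCCCCCCCCC1=CC(=O)C=C(OC)C1=O | target

**Total step count:** 3 (only 4 and 6 are purified; 2 is used as a solution).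
**Longest linear sequence:** 3.

**Steps most likely to fail**

Step 3 (the proposed photoredox oxygenation). Likely failure modes are slow capture of the cation radical by water, biaryl coupling, and photolysis of the alkylquinone product. The fallback uses known chemistry, sets out from 4 and comes back at 6. One of the two equivalent methyl ethers of 4 is cleaved with sodium ethanethiolate in DMF at 140 °C (SN2 demethylation; the phenoxide formed protects the second ether) to give 3-heptadecyl-5-methoxyphenol F1. F1 is then oxidised with Fremy's salt (potassium nitrosodisulfonate, KH2PO4 buffer, Aliquat 336, CH2Cl2/H2O, rt; Teuber oxidation) at the free position para to the hydroxyl, which lies between the chain and the methoxy group, to give 6.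

Step 2 (Csp3–Csp3 coupling). The likely failure mode is halogen–metal exchange giving bibenzyl and dotriacontane. The fallback sets out from 1 and comes back at 4. 1 is heated with PPh3 (toluene, reflux) to give hexadecyltriphenylphosphonium bromide F2. Its ylide (NaHMDS, THF, −78 °C) is condensed with commercial 3,5-dimethoxybenzaldehyde in a Wittig reaction to give 1-(heptadec-1-en-1-yl)-3,5-dimethoxybenzene F3 as a Z-rich Z/E mixture. Hydrogenation of both isomers (H2 1 atm, 10% Pd/C, EtOAc) gives 4.

Step 1 (Grignard formation). Likely failure modes are poor initiation and Wurtz coupling to dotriacontane. The fallback reverses the polarity of the coupling, sets out from 3 (with 1 as the electrophile) and comes back at 4, so steps 1 and 2 are both replaced. Zinc dust with LiCl inserts into the benzylic C–Br bond of 3 (THF, 25 °C) to give (3,5-dimethoxybenzyl)zinc bromide F4. F4 is cross-coupled with 1 under nickel catalysis (Ni(acac)2 10 mol%, 4-fluorostyrene 20 mol%, Bu4NI, THF/NMP, 0 °C → rt; Negishi-type alkyl–alkyl coupling) to give 4.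

**Further compounds**
F1 | step 3 | 3-heptadecyl-5-methoxyphenol | CCCCCCCCCCCCCCCCCc1cc(O)cc(OC)c1
F2 | step 2 | hexadecyltriphenylphosphonium bromide | CCCCCCCCCCCCCCCC[P+](c1ccccc1)(c1ccccc1)c1ccccc1.[Br-]
F3 | step 2 | (Z)-1-(heptadec-1-en-1-yl)-3,5-dimethoxybenzene (major isomer of the Z/E mixture) | CCCCCCCCCCCCCCC/C=C\c1cc(OC)cc(OC)c1
F4 | step 1 | (3,5-dimethoxybenzyl)zinc bromide | COc1cc(C[Zn]Br)cc(OC)c1
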